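All runs come from a simulation on assumed constants, and the scatter is random.

Percent per second is a poor unit here, since a straight line runs past the charge. We reckon instead with the fraction of substrate not yet turned into target.

| flask | substrate | partner | remark | time |
|---|---|---|---|---|
| summer | 5.0 × 10⁻⁴ M | 1.9 equiv | run made earlier |  |
| dusk | 5.0 × 10⁻⁴ M | 1.7 equiv | run made earlier |  |
| larch | 5.0 × 10⁻⁴ M | 1.50 equiv |  | 2.0 min |
| cedar | 5.0 × 10⁻⁴ M | 2.20 equiv |  | 2.0 min |

| run | time / s | target / % |
|---|---|---|
| summer | 12.0 | 2.3 |
| summer | 25.0 | 8.9 |
| summer | 40.0 | 24.5 |
| summer | 50.0 | 34.1 |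
| summer | 60.0 | 45.1 |
| dusk | 10.0 | 0 |
| dusk | 15.0 | 2.3 |
| dusk | 30.0 | 13.5 |
| dusk | 40.0 | 22.2 |
| dusk | 60.0 | 40.5 |

(standard deviation of a reading: 1 percentage point)

1. which of the two there is more of at the end, larch (side product / target)
2. which of the two there is more of at the end, cedar (side product / target)
3. how much target is there at the end, in percent of the substrate charged: larch
4. how much target is there at the end, in percent of the substrate charged: cedar

- the numbers in the tables scatter with a standard deviation of 1 percentage point

1. We take minus the logarithm of that fraction. From 40.0 s to 60.0 s it climbs at 0.0159 s⁻¹ in summer. From 40.0 s to 60.0 s it climbs at 0.0134 s⁻¹ in dusk.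

2. The mean of the two slopes is 0.0147 s⁻¹, at a mean charge of 1.80 of partner, and we take the slope as proportional to the equivalents of partner. Traced back, the lines reach zero after a lag (induction period) of 21.8 s.

3. Larch has 1.20 and cedar 1.76 of one number, N: the mean slope, scaled to the flask's equivalents of partner, times the time past the lag. In words, N counts the e-foldings of the unconverted fraction, so the fraction left is exp(−N).

4. We therefore reckon 69.9 % of target for larch and 82.8 % for cedar. Both N stand above ln(2), so we reckon more target than all the rest of the charge together, and we expect target to lead side product in larch and in cedar.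

5. Is one number enough? For summer at 50.0 s, N gives 35.4 % against a reading of 34.1 %. For dusk at 30.0 s, it gives 10.7 %, less than the reading of 13.5 %. The tables hold target and no side product, so N has no term for a branch.

The forecast says 70 % for larch and 85 % for cedar, with target ahead in larch and target in cedar. Its cedar figure is a little above ours. Its view of the curves: “The lag suggests an intermediate on the way to target.”

    substrate → open intermediate (k = 0.0350 s⁻¹)
    partner → second intermediate (k = 0.0240 s⁻¹)
    open intermediate + second intermediate → target (k = 57.0 L mol⁻¹ s⁻¹)
    substrate + second intermediate → side product (k = 26.0 L mol⁻¹ s⁻¹)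
    target → over-reaction product (k = 4.80 × 10⁻⁵ s⁻¹)

Larch ends at 68.9 % of target and cedar at 76.0 %, with side product at 12.7 % and 17.6 %. In cedar, N calls 17.2 % of the charge not turned into target, and the flask holds 17.6 % as side product and 5.80 % as open intermediate. A flask like cedar but with 0.550 equiv of partner scales N to 0.440, which means 35.6 % of target. That flask gives 34.9 % of target.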